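(The earlier runs and the new flask come from a simulation with made-up constants; the scatter is artificial.)

| setting | north | north-east | flask |
|---|---|---|---|
| L | 0.28 M | 0.44 M | 0.20 M |
| E | 0.18 M | 0.18 M | 0.180 M |
| D | 0.010 M | 0.010 M | 0.0100 M |
| remark | run made earlier | run made earlier |  |
| time |  |  | 3.0 h |

| run | time / h | G / % | L / % |
|---|---|---|---|
| north | 0.417 | 47 | 48 |
| north | 0.833 | 53 | 48 |
| north | 1.33 | 52 | 49 |
| north | 1.50 | 52 | 50 |
| north | 2.00 | 53 | 47 |
| north | 2.50 | 52 | 45 |
| north | 3.00 | 53 | 48 |
| north-east | 0.250 | 33 | 64 |
| north-east | 0.333 | 34 | 66 |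
| north-east | 0.500 | 38 | 67 |
| north-east | 0.833 | 36 | 64 |
| north-east | 1.33 | 36 | 63 |
| north-east | 2.00 | 33 | 65 |
| north-east | 3.00 | 33 | 66 |

(standard deviation of a reading: 1.5 percentage points)

- each molecule carries two end groups: a chain counts once for every two ends that are left, dead ends included; the units are half of the end groups of the two monomers charged
- reactions considered so far: L + E <-> G + J; J -> Z; E + D -> X; E -> Q

- average number of monomer units in a chain (unreacted monomers counted as chains of one) at 3.0 h
- part of the L that has reacted at 3.0 h

1. From the north run to the north-east run the charge of L rises from 0.28 M to 0.44 M, yet over the last 4 readings G stands at 52.5% and 34.5% of the L charged, which is 0.147 M and 0.152 M, so I read E as the limiting reagent and each plateau as the end of E.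

2. I give D its 0.010 M of E in each run and call the rest of the missing E the loss to Q, 0.0230 M north and 0.0182 M north-east; since forward L + E goes with cL and E → Q does not, each bit of G comes with an amount of Q in proportion to one over cL, and pooling the readings of the two runs gives, as a reading, 0.0353 M, the selectivity factor s, which is the cQ made per unit of ln(L charged over cL).

3. I reckon two extremes for the flask: with no loss to Q, cG reaches 0.170 M; with the loss that the cL of that first case implies, it reaches 0.103 M; I take the loss in the flask to lie between nothing and that, so by this reckoning cG lies between the two.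

4. Starting from the middle, one round gives 0.130 M and the next 0.133 M; I commit to their mean, 0.131 M, so in the flask I expect c of 65.7% and, with chains counted as units minus links, dp of 3.24.

The forecast gives dp 3.2 and c 65% on other grounds, “the system reaches equilibrium quickly”.

The flask gives dp 3.26 and c 65.9%.

    L + E ⇌ G + J (K = 1.40, k = 0.0100 M⁻¹ s⁻¹)
    J → Z (k = 0.0310 s⁻¹)
    E + D → X (k = 0.0500 M⁻¹ s⁻¹)
    E → Q (k = 3.50 × 10⁻⁴ s⁻¹)

With the backward run from G + J to L + E struck out, c in the flask stands at 66.1%, and that run makes no difference to dp. With 34.1% of L left, s gives cQ = 0.0380 M, and the flask holds 0.0383 M. In the neighbour charged with 0.31 M of E, 4.90% of L is left, so s gives 0.106 M, and that neighbour holds 0.109 M of Q.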